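## Retrosynthetic overview

1. The target is the 9-O-caffeate of (−)-lariciresinol. Three bonds are cut first: the ester C–O bond (Steglich), the benzylic CH2 (from a carbinol by ionic hydrogenation), and the bond from that carbon to the second guaiacyl ring (Grignard on a lactol). This leads to a cis-fused oxolane/γ-lactone whose lactone carbonyl is the future benzylic carbon. The lactone is a temporary ring that locks the two side chains cis.
2. Key disconnection: O1–C2 and C4–C5 of the oxolane are cut, so that O1–C5H2 leaves as formaldehyde. What remains is an arylcyclopropane fused to the same lactone (a 3-oxabicyclo[3.1.0]hexan-2-one with a removable allyl ester on the acceptor carbon).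
3. Enabling feature: the para-OH of the guaiacyl ring on oxolane C2 makes O1–C2 the 1,6-adduct of a p-quinone methide, as in lignan biosynthesis. Oxolane C4, 1,3 to C2, carries the exocyclic carbon that can be raised to carboxyl level, so C4 can be an enolate carbon. Phenolate push and dicarbonyl pull therefore open the cyclopropane bond between exactly these two atoms.
4. The cyclopropane comes from O-silyl coniferaldehyde and diallyl bromomalonate by an organocatalytic Michael-initiated ring closure, which sets the absolute configuration.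
5. Ring order: cyclopropane, then temporary γ-lactone, then oxolane (cyclopropane consumed), then lactone opened. All aromatic rings are bought.

Key step: step 5

Remark: the target is read as oxolane (2R,3S,4S), with aryl and CH2O-acyl trans and CH2O-acyl and benzyl cis. TBS = tert-butyldimethylsilyl. "C9 oxygen" means the oxygen of the CH2O group on oxolane C3.

## Route

Step 1
Reactants: 1 coniferaldehyde, (E)-3-(4-hydroxy-3-methoxyphenyl)prop-2-enal
Product: 2 (E)-3-[4-(tert-butyldimethylsilyloxy)-3-methoxyphenyl]prop-2-enal
Conditions: TBSCl, imidazole, CH2Cl2, 0 °C → rt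
Reagents that add atoms: tert-butyldimethylsilyl chloride, CC(C)(C)[Si](C)(C)Cl
Why: Imidazole-promoted silylation of a phenol, giving a silyl ether that protects the phenol now and serves as the fluoride trigger of step 5; no stereocentre is involved.

Step 2
Reactants: 3 diallyl malonate
Product: 4 diallyl 2-bromomalonate
Conditions: DBU (1.0 equiv), CBr4 (1.0 equiv), THF, −78 °C
Reagents that add atoms: carbon tetrabromide, BrC(Br)(Br)Br
Why: Polar bromine transfer from CBr4 to the DBU-generated malonate anion (the halogenation used in Bingel-type chemistry), which at −78 °C leaves the allyl C=C bonds untouched.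

Step 3
Reactants: 2 silyl coniferaldehyde; 4 diallyl 2-bromomalonate
Product: 5 diallyl (2S,3R)-2-formyl-3-[4-(tert-butyldimethylsilyloxy)-3-methoxyphenyl]cyclopropane-1,1-dicarboxylate (formyl trans to aryl)
Conditions: (R)-2-[diphenyl(trimethylsilyloxy)methyl]pyrrolidine (20 mol %), 2,6-lutidine (1.1 equiv), CH2Cl2, 0 °C → rt
Reagents that add atoms: none
Why: Organocatalytic Michael-initiated ring closure (iminium, then enamine catalysis) in which the (R)-diarylprolinol silyl ether shields one face of the E-iminium ion, so the bromomalonate carbon adds to the β-carbon to set C3 as R, and the 3-exo-tet enamine alkylation closes the ring with formyl trans to aryl (C2 S).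

Step 4
Reactants: 5 formylcyclopropane diester
Product: 7 allyl (1R,5S,6R)-6-[4-(tert-butyldimethylsilyloxy)-3-methoxyphenyl]-2-oxo-3-oxabicyclo[3.1.0]hexane-1-carboxylate (aryl exo), via hydroxymethyl diester 6 (not isolated)
Conditions: NaBH4, THF–i-PrOH, −20 °C; aq. NH4Cl; then camphorsulfonic acid (cat.), CH2Cl2, rt
Reagents that add atoms: none
Why: Chemoselective borohydride reduction of the aldehyde, then acid-catalysed 5-exo-trig lactonisation onto the only ester cis to the CH2OH group, which differentiates the two esters and fixes the quaternary centre C1 (R) while C5 and C6 stay as set.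

Step 5
Reactants: 7 cyclopropane-fused lactone ester; 8 formaldehyde (monomer, from commercial paraformaldehyde)
Product: 11 allyl (1S,5S,6R)-6-[4-(tert-butyldimethylsilyloxy)-3-methoxyphenyl]-2-oxo-3,7-dioxabicyclo[3.3.0]octane-1-carboxylate (aryl exo), via quinone methide enolate 9 (not isolated), via free phenol 10 (not isolated)
Conditions: n-Bu4NF (1.05 equiv, THF solution dried over 4 Å MS), CH2O (5 equiv, monomer in THF), THF, −40 → 0 °C; AcOH (1.1 equiv), extractive work-up; crude 10: TBSCl, imidazole, DMF, rt
Reagents that add atoms: tert-butyldimethylsilyl chloride, CC(C)(C)[Si](C)(C)Cl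
Why: Proposed new method: fluoride removes the aryl silyl group and the para-phenolate pushes open the strained, doubly acceptor-activated C1–C6 cyclopropane bond to give p-quinone methide/stabilised enolate 9, whose enolate carbon adds reversibly to formaldehyde (new C1–C8 bond) and whose new alkoxide then adds 1,6 to the quinone methide carbon (new O7–C6 bond) with rearomatisation, a net insertion of CH2=O into the cyclopropane. The closest known reaction types are the fluoride-induced opening of 2-(4-silyloxyaryl)cyclopropane-1,1-dicarboxylates through p-quinone methides with capture by carbon nucleophiles, the base-catalysed hydroxymethylation of malonates, the Lewis acid catalysed (3+2) annulation of aldehydes with donor–acceptor cyclopropanes, and the quinone methide capture by a side-chain hydroxyl that closes the oxolane rings in lignan biosynthesis. The one ring formed, the oxolane, closes by a 5-exo-trig oxa-1,6-addition. The quaternary centre C1 is controlled by the lactone ring, because only the aldol adduct with CH2O− cis to the quinone methide side chain can close (cis-bicyclo[3.3.0]octane) while the trans adduct reverts by retro-aldol (a Curtin–Hammett funnel). C6 is controlled by allylic 1,3-strain in 9 (C5–H eclipses the quinone methide ring), so the alkoxide attacks the face that places the aryl group exo and trans to C4 whatever the configuration of C6 in 7, and C5 is not touched. The step needs enolate capture by CH2O to outrun tautomerisation of 9 to the styrene and addition of outside nucleophiles, which excess monomeric CH2O, low water content and low temperature should secure, helped by the fact that 9 is only a minor partner in a fast equilibrium with the closed phenolate.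

Step 6
Reactants: 11 allyl ester lactone
Product: 13 (1S,5S,6R)-6-[4-(tert-butyldimethylsilyloxy)-3-methoxyphenyl]-3,7-dioxabicyclo[3.3.0]octan-2-one, via carboxylic acid 12 (not isolated)
Conditions: Pd(OAc)2 (5 mol %), PPh3 (20 mol %), HCO2H, Et3N, 1,4-dioxane, reflux
Reagents that add atoms: none
Why: Tsuji–Trost-type deallylation of an allyl malonate with formate (zerovalent palladium formed in situ) followed by thermal decarboxylation of malonic half-acid 12, in which protonation of the lactone enol can only give the cis-fused bicycle, so H takes the place of CO2 with retention at C1.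

Step 7
Reactants: 13 bicyclic lactone
Product: 14 (1S,5S,6R)-6-[4-(tert-butyldimethylsilyloxy)-3-methoxyphenyl]-3,7-dioxabicyclo[3.3.0]octan-2-ol (mixture of epimers at C2)
Conditions: i-Bu2AlH (1.1 equiv), CH2Cl2, −78 °C; aq. potassium sodium tartrate
Reagents that add atoms: none
Why: Partial reduction of a γ-lactone with i-Bu2AlH, which stops at the aluminium lactolate at −78 °C; the anomeric mixture is of no consequence.

Step 8
Reactants: 15 4-bromo-2-methoxyphenol
Product: 16 (4-bromo-2-methoxyphenoxy)(tert-butyl)dimethylsilane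
Conditions: TBSCl, imidazole, DMF, rt
Reagents that add atoms: tert-butyldimethylsilyl chloride, CC(C)(C)[Si](C)(C)Cl
Why: Standard phenol silylation, which makes the aryl bromide fit for metalation.

Step 9
Reactants: 14 lactol; 16 silylated aryl bromide
Product: 18 {(2R,3S,4S)-2-[4-(tert-butyldimethylsilyloxy)-3-methoxyphenyl]-4-{[4-(tert-butyldimethylsilyloxy)-3-methoxyphenyl](hydroxy)methyl}oxolan-3-yl}methanol (mixture of carbinol epimers), via arylmagnesium bromide 17 (not isolated)
Conditions: 16, Mg turnings, THF, 40 °C (3 equiv of 17); then 14, THF, 0 °C → rt; aq. NH4Cl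
Reagents that add atoms: none
Why: Grignard addition to the hydroxy aldehyde tautomer of a γ-lactol (the first equivalent of 17 is spent on the lactol OH), a standard opening of this lactol class in which addition outruns enolisation, so oxolane C4 keeps its configuration while the new carbinol centre forms as a mixture that step 12 erases.

Step 10
Reactants: 19 caffeic acid
Product: 21 (E)-3-[3,4-bis(tert-butyldimethylsilyloxy)phenyl]prop-2-enoic acid, via silyl ester 20 (not isolated)
Conditions: TBSCl (3.5 equiv), imidazole, DMF, rt; then AcOH–THF–H2O, rt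
Reagents that add atoms: tert-butyldimethylsilyl chloride, CC(C)(C)[Si](C)(C)Cl
Why: Exhaustive silylation followed by selective hydrolysis of the far more labile silyl ester under mild acid, which aryl silyl ethers tolerate.

Step 11
Reactants: 18 diol; 21 bis-silyl caffeic acid
Product: 22 {(2R,3S,4S)-2-[4-(tert-butyldimethylsilyloxy)-3-methoxyphenyl]-4-{[4-(tert-butyldimethylsilyloxy)-3-methoxyphenyl](hydroxy)methyl}oxolan-3-yl}methyl (E)-3-[3,4-bis(tert-butyldimethylsilyloxy)phenyl]prop-2-enoate
Conditions: 21 (1.0 equiv), DCC (1.1 equiv), DMAP (10 mol %), CH2Cl2, 0 °C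
Reagents that add atoms: none
Why: Steglich esterification, selective for the unhindered primary alcohol over the hindered secondary benzylic alcohol with one equivalent of acid at 0 °C; the ester also keeps the C9 oxygen from capturing the cation of step 12.

Step 12
Reactants: 22 hydroxy ester
Product: 23 {(2R,3S,4S)-2-[4-(tert-butyldimethylsilyloxy)-3-methoxyphenyl]-4-{[4-(tert-butyldimethylsilyloxy)-3-methoxyphenyl]methyl}oxolan-3-yl}methyl (E)-3-[3,4-bis(tert-butyldimethylsilyloxy)phenyl]prop-2-enoate
Conditions: Et3SiH (5 equiv), BF3·OEt2 (1.5 equiv), CH2Cl2, −78 → −40 °C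
Reagents that add atoms: none
Why: Ionic hydrogenation, in which the free secondary alcohol para to a silyloxy group ionises irreversibly to a benzylic cation that silane hydride traps, whereas ionisation of the cyclic benzylic ether is undone by ring re-closure at this temperature, and neither the acylated C9 oxygen nor the trans-disposed ring A can reach the cation.

Step 13
Reactants: 23 tetrasilyl ether
Product: 24 target, [(2R,3S,4S)-2-(4-hydroxy-3-methoxyphenyl)-4-[(4-hydroxy-3-methoxyphenyl)methyl]oxolan-3-yl]methyl (E)-3-(3,4-dihydroxyphenyl)prop-2-enoate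
Conditions: Et3N·3HF, THF, rt, argon
Reagents that add atoms: none
Why: Fluoride cleavage of four aryl silyl ethers under slightly acidic conditions, which should spare the cinnamate ester, the E-alkene and the p-hydroxybenzyl ether and keep the catechol from oxidising; no stereocentre is touched.

## Compound list

1 | coniferaldehyde | COc1cc(/C=C/C=O)ccc1O | starting material
2 | (E)-3-[4-(TBS-oxy)-3-methoxyphenyl]prop-2-enal | COc1cc(/C=C/C=O)ccc1O[Si](C)(C)C(C)(C)C | intermediate
3 | diallyl malonate | C=CCOC(=O)CC(=O)OCC=C | starting material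
4 | diallyl 2-bromomalonate | C=CCOC(=O)C(Br)C(=O)OCC=C | intermediate
5 | diallyl (2S,3R)-2-formyl-3-[4-(TBS-oxy)-3-methoxyphenyl]cyclopropane-1,1-dicarboxylate | O=C[C@H]1[C@H](c2ccc(O[Si](C)(C)C(C)(C)C)c(OC)c2)C1(C(=O)OCC=C)C(=O)OCC=C | intermediate
6 | diallyl (2S,3R)-2-(hydroxymethyl)-3-[4-(TBS-oxy)-3-methoxyphenyl]cyclopropane-1,1-dicarboxylate | OC[C@H]1[C@H](c2ccc(O[Si](C)(C)C(C)(C)C)c(OC)c2)C1(C(=O)OCC=C)C(=O)OCC=C | intermediate
7 | allyl (1R,5S,6R)-6-[4-(TBS-oxy)-3-methoxyphenyl]-2-oxo-3-oxabicyclo[3.1.0]hexane-1-carboxylate | O=C1OC[C@H]2[C@H](c3ccc(O[Si](C)(C)C(C)(C)C)c(OC)c3)[C@@]12C(=O)OCC=C | intermediate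
8 | formaldehyde | C=O | starting material
9 | tetrabutylammonium enolate of allyl 4-[(3-methoxy-4-oxocyclohexa-2,5-dien-1-ylidene)methyl]-2-oxooxolane-3-carboxylate (C4 configured as C5 of 7) | O=C1OC[C@@H](C=C2C=CC(=O)C(OC)=C2)[C-]1C(=O)OCC=C.CCCC[N+](CCCC)(CCCC)CCCC | intermediate
10 | allyl (1S,5S,6R)-6-(4-hydroxy-3-methoxyphenyl)-2-oxo-3,7-dioxabicyclo[3.3.0]octane-1-carboxylate | O=C1OC[C@H]2[C@H](c3ccc(O)c(OC)c3)OC[C@@]12C(=O)OCC=C | intermediate
11 | allyl (1S,5S,6R)-6-[4-(TBS-oxy)-3-methoxyphenyl]-2-oxo-3,7-dioxabicyclo[3.3.0]octane-1-carboxylate | O=C1OC[C@H]2[C@H](c3ccc(O[Si](C)(C)C(C)(C)C)c(OC)c3)OC[C@@]12C(=O)OCC=C | intermediate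
12 | (1S,5S,6R)-6-[4-(TBS-oxy)-3-methoxyphenyl]-2-oxo-3,7-dioxabicyclo[3.3.0]octane-1-carboxylic acid | O=C1OC[C@H]2[C@H](c3ccc(O[Si](C)(C)C(C)(C)C)c(OC)c3)OC[C@@]12C(=O)O | intermediate
13 | (1S,5S,6R)-6-[4-(TBS-oxy)-3-methoxyphenyl]-3,7-dioxabicyclo[3.3.0]octan-2-one | O=C1OC[C@H]2[C@H](c3ccc(O[Si](C)(C)C(C)(C)C)c(OC)c3)OC[C@@H]12 | intermediate
14 | (1S,5S,6R)-6-[4-(TBS-oxy)-3-methoxyphenyl]-3,7-dioxabicyclo[3.3.0]octan-2-ol, C2 epimers | OC1OC[C@H]2[C@H](c3ccc(O[Si](C)(C)C(C)(C)C)c(OC)c3)OC[C@@H]12 | intermediate
15 | 4-bromo-2-methoxyphenol | COc1cc(Br)ccc1O | starting material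
16 | (4-bromo-2-methoxyphenoxy)(tert-butyl)dimethylsilane | COc1cc(Br)ccc1O[Si](C)(C)C(C)(C)C | intermediate
17 | [4-(TBS-oxy)-3-methoxyphenyl]magnesium bromide | COc1cc([Mg]Br)ccc1O[Si](C)(C)C(C)(C)C | intermediate
18 | diol, (2R,3S,4S)-oxolane with 3-CH2OH and 4-CH(OH)aryl, carbinol epimers | COc1cc(C(O)[C@@H]2CO[C@@H](c3ccc(O[Si](C)(C)C(C)(C)C)c(OC)c3)[C@@H]2CO)ccc1O[Si](C)(C)C(C)(C)C | intermediate
19 | caffeic acid | OC(=O)/C=C/c1ccc(O)c(O)c1 | starting material
20 | TBS (E)-3-[3,4-bis(TBS-oxy)phenyl]prop-2-enoate | CC(C)(C)[Si](C)(C)OC(=O)/C=C/c1ccc(O[Si](C)(C)C(C)(C)C)c(O[Si](C)(C)C(C)(C)C)c1 | intermediate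
21 | (E)-3-[3,4-bis(TBS-oxy)phenyl]prop-2-enoic acid | OC(=O)/C=C/c1ccc(O[Si](C)(C)C(C)(C)C)c(O[Si](C)(C)C(C)(C)C)c1 | intermediate
22 | primary caffeate ester of 18 (tetrasilyl, free benzylic OH) | COc1cc(C(O)[C@@H]2CO[C@@H](c3ccc(O[Si](C)(C)C(C)(C)C)c(OC)c3)[C@@H]2COC(=O)/C=C/c2ccc(O[Si](C)(C)C(C)(C)C)c(O[Si](C)(C)C(C)(C)C)c2)ccc1O[Si](C)(C)C(C)(C)C | intermediate
23 | tetra-O-TBS target | COc1cc(C[C@@H]2CO[C@@H](c3ccc(O[Si](C)(C)C(C)(C)C)c(OC)c3)[C@@H]2COC(=O)/C=C/c2ccc(O[Si](C)(C)C(C)(C)C)c(O[Si](C)(C)C(C)(C)C)c2)ccc1O[Si](C)(C)C(C)(C)C | intermediate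
24 | CNP0132883.1, 9-O-caffeoyl-(−)-lariciresinol | COc1cc(C[C@@H]2CO[C@@H](c3ccc(O)c(OC)c3)[C@@H]2COC(=O)/C=C/c2ccc(O)c(O)c2)ccc1O | target

## Step count and risks

Total steps: 13. Longest linear sequence: 10 (steps 1, 3, 4, 5, 6, 7, 9, 11, 12, 13).

**Step 5 (the proposed new method).**
- What may go wrong: the quinone methide may tautomerise to the styrene, with loss of the C5 stereocentre. It may be captured by water, fluoride or hemiformal oxygen. The unproductive trans aldol adduct may be protonated before it can revert.
- Fallback (from 7, back at 11): 7 is treated with paraformaldehyde and catalytic Sn(OTf)2 in CH2Cl2. This is the established Lewis acid catalysed (3+2) annulation of aldehydes with 2-arylcyclopropane-1,1-dicarboxylates, in which the carbonyl oxygen attacks the benzylic carbon with inversion before the aldol closure.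
- From exo-aryl 7 this should give, with the silyl ether untouched, the endo-aryl epimer allyl (1S,5S,6S)-6-[4-(tert-butyldimethylsilyloxy)-3-methoxyphenyl]-2-oxo-3,7-dioxabicyclo[3.3.0]octane-1-carboxylate F1.
- F1 is then equilibrated at the benzylic ether carbon with catalytic camphorsulfonic acid in CH2Cl2, the known acid epimerisation of 6-aryl-3,7-dioxabicyclo[3.3.0]octanes. Compound 11 is separated and F1 is recycled.

**Step 12.**
- What may go wrong: the oxolane C2–O1 bond may ionise and be reduced in competition. The cation may lose the proton at C4, which would scramble that centre.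
- Fallback (from 22, back at 23): a radical Barton–McCombie deoxygenation replaces the cationic one. Compound 22 is treated with 1,1'-thiocarbonyldiimidazole and DMAP in CH2Cl2 to give the O-(imidazol-1-ylthiocarbonyl) derivative of 22 F2.
- F2 is reduced with Bu3SnH and AIBN in toluene at 80 °C to give 23. The benzylic radical is quenched without touching ethers, and no neighbouring stereocentre is involved.

**Step 3.**
- What may go wrong: the electron-rich enal may form its iminium ion slowly. The bromomalonate may N-alkylate the catalyst. Base may open the donor–acceptor cyclopropane to the α-substituted enal, with erosion of enantiomeric purity.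
- Fallback (from 2 and 3, back at 5, skipping step 2): conjugate addition and ring closure are separated. The same (R)-catalyst with benzoic acid in ethanol mediates the well-established Michael addition of malonate 3 to enal 2, giving diallyl 2-{(1S)-1-[4-(tert-butyldimethylsilyloxy)-3-methoxyphenyl]-3-oxopropyl}malonate F3.
- F3 is then closed oxidatively with I2 and DBU in CH2Cl2: the malonate carbon is iodinated and the aldehyde enolate alkylates it (3-exo-tet) to give the trans cyclopropane 5.

## Further compounds

F1 | step 5 | allyl (1S,5S,6S)-6-[4-(tert-butyldimethylsilyloxy)-3-methoxyphenyl]-2-oxo-3,7-dioxabicyclo[3.3.0]octane-1-carboxylate | O=C1OC[C@H]2[C@@H](c3ccc(O[Si](C)(C)C(C)(C)C)c(OC)c3)OC[C@@]12C(=O)OCC=C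
F2 | step 12 | O-(imidazol-1-ylthiocarbonyl) derivative of 22 | COc1cc(C(OC(=S)n4ccnc4)[C@@H]2CO[C@@H](c3ccc(O[Si](C)(C)C(C)(C)C)c(OC)c3)[C@@H]2COC(=O)/C=C/c2ccc(O[Si](C)(C)C(C)(C)C)c(O[Si](C)(C)C(C)(C)C)c2)ccc1O[Si](C)(C)C(C)(C)C
F3 | step 3 | diallyl 2-{(1S)-1-[4-(tert-butyldimethylsilyloxy)-3-methoxyphenyl]-3-oxopropyl}malonate | O=CC[C@H](c1ccc(O[Si](C)(C)C(C)(C)C)c(OC)c1)C(C(=O)OCC=C)C(=O)OCC=C
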